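**Retrosynthetic overview**

1. The route rests on the cis pair C3a/C8a of the five-membered ring: C3a carries C4 with its exocyclic methylene and C8a carries the oxidised carbon C8, so C8–C8a–C3a–C4=CH2 is a γ,δ-unsaturated carboxyl array, the retron of an ester-enolate Claisen rearrangement.
2. The five-membered ring is made first: C8a–C3a is formed by Ireland–Claisen ring contraction of the nine-membered Z,Z-dienyl lactone 16, which also leaves the methylene on C4.
3. Lactone 16 is opened at the ester bond and at C3–C3a: alkyne 6 (C1 centre from (R)-citramalic acid) and Z-iodoalkene 11 (but-3-yn-1-ol, silylformylation) are joined by Sonogashira coupling, cis-semireduction and lactonisation.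
4. The seven-membered ring is made second: C6–C7 by alkylation of side-chain sulfone 32 (C11 from (R)-methylsuccinate, C13 by CBS reduction) with iodide 22, then C7–C8 by sulfonyl-carbanion acylation of the C8 ester; desulfonylation sets C7.
5. The end game is desilylation, acetylation of the C13 hydroxyl and hydroxyl-directed reduction of the C8 ketone.

Key step: step 14

**Remarks on the chemistry**

- Numbering: azulene numbering for the bicycle (C1 to C8a); the side chain is C11 (methine on C7), C12, C13 (acetoxy carbon), C14=C15.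
- Compound 23, the 4-methyl half-ester of (R)-methylsuccinic acid, is taken as the commercial, regiochemically differentiated form of (R)-methylsuccinate.
- Sulfones 34 and 36 are carried as mixtures at C7; this centre is set only in step 27.

**Route**

Step 1
Reactants: 1 (R)-citramalic acid
Product: 2 dimethyl (2R)-2-hydroxy-2-methylbutanedioate
Conditions: HCl (1.25 M in MeOH), MeOH, 23 °C
Reagents that add atoms: methanol (CO)
Why: Fischer esterification under mild acid should leave the tertiary carbinol, and with it the future C1 centre, untouched.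

Step 2
Reactants: 2 dimethyl (2R)-2-hydroxy-2-methylbutanedioate
Product: 3 methyl (3R)-3,4-dihydroxy-3-methylbutanoate
Conditions: BH3·SMe2, NaBH4 (5 mol %), THF, 0 → 23 °C; then MeOH
Reagents that add atoms: none
Why: Chelation-controlled borane reduction: the alkoxyborane formed at the free hydroxyl should deliver hydride only to the neighbouring ester, so the distal ester (future C8) is kept and the stereocentre is not involved.

Step 3
Reactants: 3 methyl (3R)-3,4-dihydroxy-3-methylbutanoate (used crude)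
Product: 4 methyl (3R)-3-methyl-3,4-bis[(triethylsilyl)oxy]butanoate
Conditions: Et3SiOTf, 2,6-lutidine, CH2Cl2, −78 → 0 °C
Reagents that add atoms: triethylsilyl trifluoromethanesulfonate (CC[Si](CC)(CC)OS(=O)(=O)C(F)(F)F)
Why: Silylation with the silyl triflate is strong enough for the tertiary hydroxyl, and immediate bis-silylation should forestall lactonisation of the diol ester.

Step 4
Reactants: 4 methyl (3R)-3-methyl-3,4-bis[(triethylsilyl)oxy]butanoate
Product: 5 methyl (3R)-3-methyl-4-oxo-3-[(triethylsilyl)oxy]butanoate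
Conditions: (COCl)2, DMSO, CH2Cl2, −78 → −40 °C; Et3N, −78 → 0 °C
Reagents that add atoms: none
Why: Swern oxidation applied to silyl ethers cleaves and oxidises a primary triethylsilyl ether directly while the hindered tertiary one is inert, which should give the non-enolisable α-silyloxy aldehyde.

Step 5
Reactants: 5 methyl (3R)-3-methyl-4-oxo-3-[(triethylsilyl)oxy]butanoate
Product: 6 methyl (3R)-3-methyl-3-[(triethylsilyl)oxy]pent-4-ynoate
Conditions: dimethyl (1-diazo-2-oxopropyl)phosphonate, K2CO3, MeOH, 0 → 23 °C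
Reagents that add atoms: dimethyl (1-diazo-2-oxopropyl)phosphonate (COP(=O)(OC)C(=[N+]=[N-])C(C)=O)
Why: Seyferth–Gilbert homologation with the Ohira–Bestmann reagent adds C3; the aldehyde has no α-hydrogen, so C1 cannot epimerise under the mild carbonate conditions.

Step 6
Reactants: 7 but-3-yn-1-ol
Product: 8 1-[(but-3-yn-1-yloxy)methyl]-4-methoxybenzene
Conditions: NaH, 4-MeOC6H4CH2Cl, Bu4NI (cat.), THF/DMF, 0 → 23 °C
Reagents that add atoms: 4-methoxybenzyl chloride (COc1ccc(CCl)cc1)
Why: Williamson etherification protects the future C6 oxygen with a group that survives base and is removed oxidatively later.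

Step 7
Reactants: 8 1-[(but-3-yn-1-yloxy)methyl]-4-methoxybenzene
Product: 9 (2Z)-3-[dimethyl(phenyl)silyl]-2-{2-[(4-methoxybenzyl)oxy]ethyl}prop-2-enal
Conditions: PhMe2SiH, CO (20 bar), Rh4(CO)12 (0.5 mol %), Et3N, toluene, 100 °C
Reagents that add atoms: dimethylphenylsilane (C[SiH](C)c1ccccc1); carbon monoxide ([C-]#[O+])
Why: Rhodium-catalysed silylformylation of a terminal alkyne is a syn addition that puts silicon on the terminal carbon (C3a) and the formyl group on the internal carbon (C4), so Si and CHO should be cis and the later C3a=C4 geometry is fixed here.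

Step 8
Reactants: 9 (2Z)-3-[dimethyl(phenyl)silyl]-2-{2-[(4-methoxybenzyl)oxy]ethyl}prop-2-enal
Product: 10 (2Z)-3-[dimethyl(phenyl)silyl]-2-{2-[(4-methoxybenzyl)oxy]ethyl}prop-2-en-1-ol
Conditions: NaBH4, CeCl3·7H2O, MeOH, −20 °C
Reagents that add atoms: none
Why: Luche 1,2-reduction of the enal should give the allylic alcohol without touching the vinylsilane or its geometry.

Step 9
Reactants: 10 (2Z)-3-[dimethyl(phenyl)silyl]-2-{2-[(4-methoxybenzyl)oxy]ethyl}prop-2-en-1-ol
Product: 11 (2Z)-3-iodo-2-{2-[(4-methoxybenzyl)oxy]ethyl}prop-2-en-1-ol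
Conditions: N-iodosuccinimide, 2,6-lutidine, (CF3)2CHOH, 0 °C
Reagents that add atoms: N-iodosuccinimide (O=C1CCC(=O)N1I)
Why: ipso-Iododesilylation of a vinylsilane in this solvent proceeds with retention through the β-silyl cation, so iodine should end up cis to CH2OH; the buffer, low temperature and short time are meant to spare the anisyl ring.

Step 10
Reactants: 6 methyl (3R)-3-methyl-3-[(triethylsilyl)oxy]pent-4-ynoate; 11 (2Z)-3-iodo-2-{2-[(4-methoxybenzyl)oxy]ethyl}prop-2-en-1-ol
Product: 12 methyl (3R,6Z)-7-(hydroxymethyl)-9-[(4-methoxybenzyl)oxy]-3-methyl-3-[(triethylsilyl)oxy]non-6-en-4-ynoate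
Conditions: PdCl2(PPh3)2 (5 mol %), CuI (10 mol %), Et3N, THF, 23 °C
Reagents that add atoms: none
Why: Sonogashira coupling forms C3–C3a with retention of the iodoalkene geometry and tolerates the free alcohol, the ester and both ethers.

Step 11
Reactants: 12 methyl (3R,6Z)-7-(hydroxymethyl)-9-[(4-methoxybenzyl)oxy]-3-methyl-3-[(triethylsilyl)oxy]non-6-en-4-ynoate
Product: 13 methyl (3R,4Z,6Z)-7-(hydroxymethyl)-9-[(4-methoxybenzyl)oxy]-3-methyl-3-[(triethylsilyl)oxy]nona-4,6-dienoate
Conditions: Zn dust activated with Cu(OAc)2 and AgNO3, MeOH/H2O (1:1), 23 → 40 °C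
Reagents that add atoms: none
Why: Activated-zinc semireduction is specific for alkynes conjugated with an alkene and delivers the cis alkene without over-reduction, so the Z,Z-diene should result.

Step 12
Reactants: 13 methyl (3R,4Z,6Z)-7-(hydroxymethyl)-9-[(4-methoxybenzyl)oxy]-3-methyl-3-[(triethylsilyl)oxy]nona-4,6-dienoate
Product: 14 (3R,4Z,6Z)-7-(hydroxymethyl)-9-[(4-methoxybenzyl)oxy]-3-methyl-3-[(triethylsilyl)oxy]nona-4,6-dienoic acid
Conditions: LiOH·H2O, THF/MeOH/H2O, 0 → 23 °C; 1 M HCl to pH 4 at 0 °C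
Reagents that add atoms: lithium hydroxide ([Li+].[OH-])
Why: Saponification of the unhindered methyl ester should proceed without loss of the hindered tertiary silyl ether.

Step 13
Reactants: 14 (3R,4Z,6Z)-7-(hydroxymethyl)-9-[(4-methoxybenzyl)oxy]-3-methyl-3-[(triethylsilyl)oxy]nona-4,6-dienoic acid
Product: 16 (4R,5Z,7Z)-8-{2-[(4-methoxybenzyl)oxy]ethyl}-4-methyl-4-[(triethylsilyl)oxy]-4,9-dihydrooxonin-2(3H)-one, via mixed anhydride 15 (not isolated)
Conditions: 2,4,6-Cl3C6H2COCl, Et3N, THF, 23 °C; then slow addition to DMAP, toluene, 80 °C (about 1 mM)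
Reagents that add atoms: none
Why: Yamaguchi lactonisation; the two Z alkenes and the quaternary C1 should fold the chain so that the hydroxyl and the activated acyl group lie close, which is what a nine-membered closure needs under high dilution.

Step 14
Reactants: 16 (4R,5Z,7Z)-8-{2-[(4-methoxybenzyl)oxy]ethyl}-4-methyl-4-[(triethylsilyl)oxy]-4,9-dihydrooxonin-2(3H)-one
Product: 19 (1S,2S,5S)-5-{4-[(4-methoxybenzyl)oxy]but-1-en-2-yl}-2-methyl-2-[(triethylsilyl)oxy]cyclopent-3-ene-1-carboxylic acid, via silyl ketene acetal 17 (not isolated), via trimethylsilyl ester 18 (not isolated)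
Conditions: Me3SiCl/Et3N, THF, −78 °C; LiN(i-Pr)2, −78 °C; then 23 °C and toluene, 80 °C; aqueous citric acid
Reagents that add atoms: none
Why: LiN(i-Pr)2 deprotonates C8a in the presence of Me3SiCl, so the lactone enolate is silylated at once to ketene acetal 17 (endocyclic C8=C8a, ring oxygen and C1 necessarily cis), which should suppress β-elimination of the C1 silyloxy group; 17 then undergoes the [3,3]-sigmatropic shift in which C8a bonds to C3a while the allylic C–O bond breaks, giving silyl ester 18 and, after hydrolysis, acid 19. The closest known reaction type is the Ireland–Claisen ring contraction of medium and large allylic lactones to cis-2-alkenylcycloalkanecarboxylic acids. The five-membered ring closes by this transannular pericyclic C–C bond formation through a boat-like six-centre transition state bridged by C1–C2=C3, a contraction from nine to five ring atoms driven by relief of medium-ring strain and by formation of the carboxyl C=O. C8a and C3a are set together: both reacting termini are held cis in the nine-membered ring, so C8 and the C4 alkenyl group must end up cis on the cyclopentene, and the breaking C–O bond leaves the methylene exactly on C4. The selectivity that has to be secured is the facial one relative to the existing C1 centre: in the boat the C1 substituent syn to the ketene acetal carbon eclipses the ring oxygen, so the small methyl is expected there and the bulky Et3SiO group on the other face, which places C8 cis to the C1 methyl as in the target. The Z geometry of C2=C3 and of C3a=C4, fixed in steps 7 to 11, is what makes this transition state reachable.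

Step 15
Reactants: 19 (1S,2S,5S)-5-{4-[(4-methoxybenzyl)oxy]but-1-en-2-yl}-2-methyl-2-[(triethylsilyl)oxy]cyclopent-3-ene-1-carboxylic acid
Product: 20 methyl (1S,2S,5S)-5-{4-[(4-methoxybenzyl)oxy]but-1-en-2-yl}-2-methyl-2-[(triethylsilyl)oxy]cyclopent-3-ene-1-carboxylate
Conditions: Me3SiCHN2, toluene/MeOH (4:1), 0 °C
Reagents that add atoms: (trimethylsilyl)diazomethane (C[Si](C)(C)C=[N+]=[N-])
Why: Diazoalkane O-methylation is neutral, so C8a, now α to the ester, should not epimerise.

Step 16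
Reactants: 20 methyl (1S,2S,5S)-5-{4-[(4-methoxybenzyl)oxy]but-1-en-2-yl}-2-methyl-2-[(triethylsilyl)oxy]cyclopent-3-ene-1-carboxylate
Product: 21 methyl (1S,2S,5S)-5-(4-hydroxybut-1-en-2-yl)-2-methyl-2-[(triethylsilyl)oxy]cyclopent-3-ene-1-carboxylate
Conditions: DDQ, CH2Cl2/pH 7 buffer (10:1), 0 °C
Reagents that add atoms: none
Why: Oxidative cleavage of the electron-rich 4-methoxybenzyl ether by DDQ should leave the silyl ether, the ester and both isolated alkenes alone.

Step 17
Reactants: 21 methyl (1S,2S,5S)-5-(4-hydroxybut-1-en-2-yl)-2-methyl-2-[(triethylsilyl)oxy]cyclopent-3-ene-1-carboxylate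
Product: 22 methyl (1S,2S,5S)-5-(4-iodobut-1-en-2-yl)-2-methyl-2-[(triethylsilyl)oxy]cyclopent-3-ene-1-carboxylate
Conditions: I2, PPh3, imidazole, CH2Cl2, 0 → 23 °C
Reagents that add atoms: iodine (II)
Why: Appel-type iodination converts the primary C6 alcohol into the iodide by SN2 displacement of the alkoxyphosphonium ion under near-neutral conditions.

Step 18
Reactants: 23 (2R)-4-methoxy-2-methyl-4-oxobutanoic acid
Product: 25 (4R)-4-methyloxolan-2-one, via hydroxy ester 24 (not isolated)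
Conditions: BH3·SMe2, THF, 0 → 23 °C; MeOH; then TsOH·H2O (cat.), CH2Cl2, 23 °C
Reagents that add atoms: none
Why: Borane reduces the carboxylic acid chemoselectively beside the methyl ester and the γ-hydroxy ester lactonises under acid catalysis, which differentiates the two ends without touching the C11 centre.

Step 19
Reactants: 25 (4R)-4-methyloxolan-2-one
Product: 26 (3R)-3-methyl-4-(phenylsulfanyl)butanoic acid
Conditions: PhSH, NaH, DMF, 0 → 110 °C; then 1 M HCl
Reagents that add atoms: thiophenol (Sc1ccccc1)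
Why: Thiolate opening of a γ-lactone by SN2 attack at the alkyl C–O carbon puts sulfur on the future C7 and frees the carboxyl that becomes C13; the stereocentre is not a reaction site.

Step 20
Reactants: 26 (3R)-3-methyl-4-(phenylsulfanyl)butanoic acid
Product: 28 (3R)-N-methoxy-N,3-dimethyl-4-(phenylsulfanyl)butanamide, via acyl imidazole 27 (not isolated)
Conditions: 1,1'-carbonyldiimidazole, CH2Cl2, 0 → 23 °C; then MeNH(OMe)·HCl
Reagents that add atoms: N,O-dimethylhydroxylamine hydrochloride (CNOC.Cl)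
Why: Weinreb amide formation through the acyl imidazole is a standard amide coupling that prepares C13 for a single organometallic addition.

Step 21
Reactants: 28 (3R)-N-methoxy-N,3-dimethyl-4-(phenylsulfanyl)butanamide
Product: 29 (6R)-2,6-dimethyl-7-(phenylsulfanyl)hept-2-en-4-one
Conditions: Me2C=CHMgBr, THF, 0 °C; aqueous NH4Cl
Reagents that add atoms: (2-methylprop-1-en-1-yl)magnesium bromide (CC(C)=C[Mg]Br)
Why: Grignard addition to a Weinreb amide stops at the chelated tetrahedral intermediate, so the enone carrying C14=C15 should form without over-addition.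

Step 22
Reactants: 29 (6R)-2,6-dimethyl-7-(phenylsulfanyl)hept-2-en-4-one
Product: 30 (4R,6R)-2,6-dimethyl-7-(phenylsulfanyl)hept-2-en-4-ol
Conditions: (S)-2-methyl-CBS-oxazaborolidine (20 mol %), BH3·SMe2, THF, −30 °C; MeOH
Reagents that add atoms: none
Why: Corey–Bakshi–Shibata reduction under reagent control: with the alkenyl group as the large substituent the (S)-catalyst is expected to give the (R)-carbinol at C13, independently of the remote C11 centre.

Step 23
Reactants: 30 (4R,6R)-2,6-dimethyl-7-(phenylsulfanyl)hept-2-en-4-ol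
Product: 31 tert-butyl{[(4R,6R)-2,6-dimethyl-7-(phenylsulfanyl)hept-2-en-4-yl]oxy}dimethylsilane
Conditions: t-BuMe2SiCl, imidazole, DMF, 23 °C
Reagents that add atoms: tert-butyldimethylsilyl chloride (CC(C)(C)[Si](C)(C)Cl)
Why: Silylation masks the C13 hydroxyl against the carbanion chemistry to come and removes the allylic-alcohol directing effect before the sulfur oxidation.

Step 24
Reactants: 31 tert-butyl{[(4R,6R)-2,6-dimethyl-7-(phenylsulfanyl)hept-2-en-4-yl]oxy}dimethylsilane
Product: 32 {[(4R,6R)-7-(benzenesulfonyl)-2,6-dimethylhept-2-en-4-yl]oxy}(tert-butyl)dimethylsilane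
Conditions: (NH4)6Mo7O24·4H2O (10 mol %), 30% H2O2, EtOH, 0 → 23 °C
Reagents that add atoms: hydrogen peroxide (OO)
Why: Molybdate-catalysed peroxide oxidation takes a sulfide to the sulfone much faster than it epoxidises an unactivated trisubstituted alkene, so the C14=C15 bond should survive.

Step 25
Reactants: 32 {[(4R,6R)-7-(benzenesulfonyl)-2,6-dimethylhept-2-en-4-yl]oxy}(tert-butyl)dimethylsilane; 22 methyl (1S,2S,5S)-5-(4-iodobut-1-en-2-yl)-2-methyl-2-[(triethylsilyl)oxy]cyclopent-3-ene-1-carboxylate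
Product: 34 methyl (1S,2S,5S)-5-[(5RS,6R,8R)-5-(benzenesulfonyl)-8-[(tert-butyldimethylsilyl)oxy]-6,10-dimethylundeca-1,9-dien-2-yl]-2-methyl-2-[(triethylsilyl)oxy]cyclopent-3-ene-1-carboxylate, via lithiated sulfone 33 (not isolated)
Conditions: 32, n-BuLi, THF, −78 °C; DMPU; then 22, −78 → −30 °C
Reagents that add atoms: none
Why: Alkylation of the α-sulfonyl carbanion by the primary homoallylic iodide (SN2) forms C6–C7, and at low temperature the soft carbanion should neither attack the hindered ester nor deprotonate the shielded C8a–H.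

Step 26
Reactants: 34 methyl (1S,2S,5S)-5-[(5RS,6R,8R)-5-(benzenesulfonyl)-8-[(tert-butyldimethylsilyl)oxy]-6,10-dimethylundeca-1,9-dien-2-yl]-2-methyl-2-[(triethylsilyl)oxy]cyclopent-3-ene-1-carboxylate
Product: 36 (1S,3aS,7RS,8aS)-7-(benzenesulfonyl)-7-[(2R,4R)-4-[(tert-butyldimethylsilyl)oxy]-6-methylhept-5-en-2-yl]-1-methyl-4-methylidene-1-[(triethylsilyl)oxy]-3a,4,5,6,7,8a-hexahydroazulen-8(1H)-one, via sulfonyl carbanion 35 (not isolated)
Conditions: LiN(i-Pr)2 (1.2 equiv), THF, −78 → −30 °C; AcOH, −78 °C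
Reagents that add atoms: none
Why: Dieckmann-type intramolecular acylation of the sulfonyl carbanion by the cis-disposed methyl ester (7-exo-trig) forms C7–C8 and the seven-membered ring; one equivalent of base and a cold quench are meant to avoid enolisation at C8a, which would expel the C1 silyloxy group.

Step 27
Reactants: 36 (1S,3aS,7RS,8aS)-7-(benzenesulfonyl)-7-[(2R,4R)-4-[(tert-butyldimethylsilyl)oxy]-6-methylhept-5-en-2-yl]-1-methyl-4-methylidene-1-[(triethylsilyl)oxy]-3a,4,5,6,7,8a-hexahydroazulen-8(1H)-one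
Product: 37 (1S,3aS,7R,8aS)-7-[(2R,4R)-4-[(tert-butyldimethylsilyl)oxy]-6-methylhept-5-en-2-yl]-1-methyl-4-methylidene-1-[(triethylsilyl)oxy]-3a,4,5,6,7,8a-hexahydroazulen-8(1H)-one
Conditions: SmI2, THF/MeOH, −78 °C
Reagents that add atoms: none
Why: Reductive desulfonylation of the β-keto sulfone gives a samarium enolate that should be protonated at C7 from the open convex face (the face of H-8a), which is also expected to be the more stable epimer with the side chain pseudo-equatorial, so both C7 epimers of 36 converge on 7R.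

Step 28
Reactants: 37 (1S,3aS,7R,8aS)-7-[(2R,4R)-4-[(tert-butyldimethylsilyl)oxy]-6-methylhept-5-en-2-yl]-1-methyl-4-methylidene-1-[(triethylsilyl)oxy]-3a,4,5,6,7,8a-hexahydroazulen-8(1H)-one
Product: 38 (1S,3aS,7R,8aS)-1-hydroxy-7-[(2R,4R)-4-hydroxy-6-methylhept-5-en-2-yl]-1-methyl-4-methylidene-3a,4,5,6,7,8a-hexahydroazulen-8(1H)-one
Conditions: HF·pyridine, pyridine, THF, 0 → 23 °C
Reagents that add atoms: none
Why: Buffered fluoride desilylation removes both silyl ethers without the basic conditions that could trigger retro-aldol cleavage or dehydration of the β-hydroxy ketone.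

Step 29
Reactants: 38 (1S,3aS,7R,8aS)-1-hydroxy-7-[(2R,4R)-4-hydroxy-6-methylhept-5-en-2-yl]-1-methyl-4-methylidene-3a,4,5,6,7,8a-hexahydroazulen-8(1H)-one
Product: 39 (4R,6R)-6-[(1S,3aS,7R,8aS)-1-hydroxy-1-methyl-4-methylidene-8-oxo-1,3a,4,5,6,7,8,8a-octahydroazulen-7-yl]-2-methylhept-2-en-4-yl acetate
Conditions: Ac2O, pyridine, DMAP (cat.), CH2Cl2, 0 °C
Reagents that add atoms: acetic anhydride (CC(=O)OC(C)=O)
Why: Acylation under these mild conditions takes the secondary C13 hydroxyl and leaves the tertiary C1 hydroxyl free, and doing it before the ketone reduction avoids having two secondary alcohols to tell apart.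

Step 30
Reactants: 39 (4R,6R)-6-[(1S,3aS,7R,8aS)-1-hydroxy-1-methyl-4-methylidene-8-oxo-1,3a,4,5,6,7,8,8a-octahydroazulen-7-yl]-2-methylhept-2-en-4-yl acetate
Product: 40 (4R,6R)-6-[(1S,3aS,7R,8S,8aR)-1,8-dihydroxy-1-methyl-4-methylidene-1,3a,4,5,6,7,8,8a-octahydroazulen-7-yl]-2-methylhept-2-en-4-yl acetate (CNP0209568.2)
Conditions: Me4NBH(OAc)3, MeCN/AcOH (1:1), −30 → −10 °C
Reagents that add atoms: none
Why: Hydroxyl-directed reduction with triacetoxyborohydride: hydride bound at the C1 oxygen is delivered to the face of C8=O on the side of H-8a, which is also the face away from the C1 methyl and the C7 side chain, so the 8S alcohol is expected while the acetate is not reduced.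

**Compound list**

1 | (R)-citramalic acid | C[C@@](O)(CC(=O)O)C(=O)O | starting material
2 | dimethyl (2R)-2-hydroxy-2-methylbutanedioate | COC(=O)C[C@@](C)(O)C(=O)OC | intermediate
3 | methyl (3R)-3,4-dihydroxy-3-methylbutanoate | COC(=O)C[C@@](C)(O)CO | intermediate
4 | methyl (3R)-3-methyl-3,4-bis[(triethylsilyl)oxy]butanoate | COC(=O)C[C@@](C)(O[Si](CC)(CC)CC)CO[Si](CC)(CC)CC | intermediate
5 | methyl (3R)-3-methyl-4-oxo-3-[(triethylsilyl)oxy]butanoate | COC(=O)C[C@@](C)(O[Si](CC)(CC)CC)C=O | intermediate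
6 | methyl (3R)-3-methyl-3-[(triethylsilyl)oxy]pent-4-ynoate | COC(=O)C[C@@](C)(O[Si](CC)(CC)CC)C#C | intermediate
7 | but-3-yn-1-ol | C#CCCO | starting material
8 | 1-[(but-3-yn-1-yloxy)methyl]-4-methoxybenzene | C#CCCOCc1ccc(OC)cc1 | intermediate
9 | (2Z)-3-[dimethyl(phenyl)silyl]-2-{2-[(4-methoxybenzyl)oxy]ethyl}prop-2-enal | O=C/C(CCOCc1ccc(OC)cc1)=C\[Si](C)(C)c1ccccc1 | intermediate
10 | (2Z)-3-[dimethyl(phenyl)silyl]-2-{2-[(4-methoxybenzyl)oxy]ethyl}prop-2-en-1-ol | OC/C(CCOCc1ccc(OC)cc1)=C\[Si](C)(C)c1ccccc1 | intermediate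
11 | (2Z)-3-iodo-2-{2-[(4-methoxybenzyl)oxy]ethyl}prop-2-en-1-ol | OC/C(CCOCc1ccc(OC)cc1)=C\I | intermediate
12 | methyl (3R,6Z)-7-(hydroxymethyl)-9-[(4-methoxybenzyl)oxy]-3-methyl-3-[(triethylsilyl)oxy]non-6-en-4-ynoate | COC(=O)C[C@@](C)(O[Si](CC)(CC)CC)C#C/C=C(\CO)CCOCc1ccc(OC)cc1 | intermediate
13 | methyl (3R,4Z,6Z)-7-(hydroxymethyl)-9-[(4-methoxybenzyl)oxy]-3-methyl-3-[(triethylsilyl)oxy]nona-4,6-dienoate | COC(=O)C[C@@](C)(O[Si](CC)(CC)CC)/C=C\C=C(/CO)CCOCc1ccc(OC)cc1 | intermediate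
14 | (3R,4Z,6Z)-7-(hydroxymethyl)-9-[(4-methoxybenzyl)oxy]-3-methyl-3-[(triethylsilyl)oxy]nona-4,6-dienoic acid | OC(=O)C[C@@](C)(O[Si](CC)(CC)CC)/C=C\C=C(/CO)CCOCc1ccc(OC)cc1 | intermediate
15 | mixed anhydride of 14 with 2,4,6-trichlorobenzoic acid | O=C(OC(=O)C[C@@](C)(O[Si](CC)(CC)CC)/C=C\C=C(/CO)CCOCc1ccc(OC)cc1)c1c(Cl)cc(Cl)cc1Cl | intermediate
16 | (4R,5Z,7Z)-8-{2-[(4-methoxybenzyl)oxy]ethyl}-4-methyl-4-[(triethylsilyl)oxy]-4,9-dihydrooxonin-2(3H)-one | O=C1C[C@@](C)(O[Si](CC)(CC)CC)/C=C\C=C(CCOCc2ccc(OC)cc2)/CO1 | intermediate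
17 | trimethylsilyl ketene acetal of 16 (C8=C8a in the ring) | C[Si](C)(C)O/C1=C/[C@@](C)(O[Si](CC)(CC)CC)/C=C\C=C(CCOCc2ccc(OC)cc2)/CO1 | intermediate
18 | trimethylsilyl ester of 19 | C[Si](C)(C)OC(=O)[C@H]1[C@@H](C(=C)CCOCc2ccc(OC)cc2)C=C[C@]1(C)O[Si](CC)(CC)CC | intermediate
19 | (1S,2S,5S)-5-{4-[(4-methoxybenzyl)oxy]but-1-en-2-yl}-2-methyl-2-[(triethylsilyl)oxy]cyclopent-3-ene-1-carboxylic acid | OC(=O)[C@H]1[C@@H](C(=C)CCOCc2ccc(OC)cc2)C=C[C@]1(C)O[Si](CC)(CC)CC | intermediate
20 | methyl (1S,2S,5S)-5-{4-[(4-methoxybenzyl)oxy]but-1-en-2-yl}-2-methyl-2-[(triethylsilyl)oxy]cyclopent-3-ene-1-carboxylate | COC(=O)[C@H]1[C@@H](C(=C)CCOCc2ccc(OC)cc2)C=C[C@]1(C)O[Si](CC)(CC)CC | intermediate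
21 | methyl (1S,2S,5S)-5-(4-hydroxybut-1-en-2-yl)-2-methyl-2-[(triethylsilyl)oxy]cyclopent-3-ene-1-carboxylate | COC(=O)[C@H]1[C@@H](C(=C)CCO)C=C[C@]1(C)O[Si](CC)(CC)CC | intermediate
22 | methyl (1S,2S,5S)-5-(4-iodobut-1-en-2-yl)-2-methyl-2-[(triethylsilyl)oxy]cyclopent-3-ene-1-carboxylate | COC(=O)[C@H]1[C@@H](C(=C)CCI)C=C[C@]1(C)O[Si](CC)(CC)CC | intermediate
23 | (2R)-4-methoxy-2-methyl-4-oxobutanoic acid | COC(=O)C[C@@H](C)C(=O)O | starting material
24 | methyl (3R)-4-hydroxy-3-methylbutanoate | COC(=O)C[C@@H](C)CO | intermediate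
25 | (4R)-4-methyloxolan-2-one | O=C1C[C@@H](C)CO1 | intermediate
26 | (3R)-3-methyl-4-(phenylsulfanyl)butanoic acid | OC(=O)C[C@@H](C)CSc1ccccc1 | intermediate
27 | 1-[(3R)-3-methyl-4-(phenylsulfanyl)butanoyl]imidazole | O=C(C[C@@H](C)CSc1ccccc1)n1ccnc1 | intermediate
28 | (3R)-N-methoxy-N,3-dimethyl-4-(phenylsulfanyl)butanamide | CON(C)C(=O)C[C@@H](C)CSc1ccccc1 | intermediate
29 | (6R)-2,6-dimethyl-7-(phenylsulfanyl)hept-2-en-4-one | CC(C)=CC(=O)C[C@@H](C)CSc1ccccc1 | intermediate
30 | (4R,6R)-2,6-dimethyl-7-(phenylsulfanyl)hept-2-en-4-ol | CC(C)=C[C@H](O)C[C@@H](C)CSc1ccccc1 | intermediate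
31 | tert-butyl{[(4R,6R)-2,6-dimethyl-7-(phenylsulfanyl)hept-2-en-4-yl]oxy}dimethylsilane | CC(C)=C[C@H](O[Si](C)(C)C(C)(C)C)C[C@@H](C)CSc1ccccc1 | intermediate
32 | {[(4R,6R)-7-(benzenesulfonyl)-2,6-dimethylhept-2-en-4-yl]oxy}(tert-butyl)dimethylsilane | CC(C)=C[C@H](O[Si](C)(C)C(C)(C)C)C[C@@H](C)CS(=O)(=O)c1ccccc1 | intermediate
33 | α-lithio derivative of sulfone 32 | CC(C)=C[C@H](O[Si](C)(C)C(C)(C)C)C[C@@H](C)C([Li])S(=O)(=O)c1ccccc1 | intermediate
34 | methyl (1S,2S,5S)-5-[(5RS,6R,8R)-5-(benzenesulfonyl)-8-[(tert-butyldimethylsilyl)oxy]-6,10-dimethylundeca-1,9-dien-2-yl]-2-methyl-2-[(triethylsilyl)oxy]cyclopent-3-ene-1-carboxylate | COC(=O)[C@H]1[C@@H](C(=C)CCC([C@H](C)C[C@H](C=C(C)C)O[Si](C)(C)C(C)(C)C)S(=O)(=O)c2ccccc2)C=C[C@]1(C)O[Si](CC)(CC)CC | intermediate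
35 | α-lithio derivative of sulfone 34 (carbanion at C7) | COC(=O)[C@H]1[C@@H](C(=C)CCC([Li])([C@H](C)C[C@H](C=C(C)C)O[Si](C)(C)C(C)(C)C)S(=O)(=O)c2ccccc2)C=C[C@]1(C)O[Si](CC)(CC)CC | intermediate
36 | (1S,3aS,7RS,8aS)-7-(benzenesulfonyl)-7-[(2R,4R)-4-[(tert-butyldimethylsilyl)oxy]-6-methylhept-5-en-2-yl]-1-methyl-4-methylidene-1-[(triethylsilyl)oxy]-3a,4,5,6,7,8a-hexahydroazulen-8(1H)-one | C=C1CCC(S(=O)(=O)c3ccccc3)([C@H](C)C[C@H](C=C(C)C)O[Si](C)(C)C(C)(C)C)C(=O)[C@H]2[C@@H]1C=C[C@]2(C)O[Si](CC)(CC)CC | intermediate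
37 | (1S,3aS,7R,8aS)-7-[(2R,4R)-4-[(tert-butyldimethylsilyl)oxy]-6-methylhept-5-en-2-yl]-1-methyl-4-methylidene-1-[(triethylsilyl)oxy]-3a,4,5,6,7,8a-hexahydroazulen-8(1H)-one | C=C1CC[C@H]([C@H](C)C[C@H](C=C(C)C)O[Si](C)(C)C(C)(C)C)C(=O)[C@H]2[C@@H]1C=C[C@]2(C)O[Si](CC)(CC)CC | intermediate
38 | (1S,3aS,7R,8aS)-1-hydroxy-7-[(2R,4R)-4-hydroxy-6-methylhept-5-en-2-yl]-1-methyl-4-methylidene-3a,4,5,6,7,8a-hexahydroazulen-8(1H)-one | C=C1CC[C@H]([C@H](C)C[C@H](C=C(C)C)O)C(=O)[C@H]2[C@@H]1C=C[C@]2(C)O | intermediate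
39 | (4R,6R)-6-[(1S,3aS,7R,8aS)-1-hydroxy-1-methyl-4-methylidene-8-oxo-1,3a,4,5,6,7,8,8a-octahydroazulen-7-yl]-2-methylhept-2-en-4-yl acetate | C=C1CC[C@H]([C@H](C)C[C@H](C=C(C)C)OC(C)=O)C(=O)[C@H]2[C@@H]1C=C[C@]2(C)O | intermediate
40 | (4R,6R)-6-[(1S,3aS,7R,8S,8aR)-1,8-dihydroxy-1-methyl-4-methylidene-1,3a,4,5,6,7,8,8a-octahydroazulen-7-yl]-2-methylhept-2-en-4-yl acetate | C=C1CC[C@H]([C@H](C)C[C@H](C=C(C)C)OC(C)=O)[C@H](O)[C@H]2[C@@H]1C=C[C@]2(C)O | target

**Totals**

Total step count: 30 steps.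
Longest linear sequence: 19 steps (steps 1 to 5, 10 to 17, 25 to 30).

**Steps most likely to fail**

1. Step 14 (Ireland–Claisen ring contraction). The lactone enolate may expel the C1 silyloxy group before it is silylated, the strained ketene acetal may decompose instead of rearranging, or the facial selectivity relative to C1 may be poor. The fallback sets out from aldehyde 5 and iodide 11 and replaces the ring contraction by an open-chain Ireland–Claisen rearrangement followed by ring-closing metathesis. Wittig methylenation of 5 (Ph3P=CH2, THF) would give methyl (3R)-3-methyl-3-[(triethylsilyl)oxy]pent-4-enoate F1, and saponification (LiOH·H2O) the acid (3R)-3-methyl-3-[(triethylsilyl)oxy]pent-4-enoic acid F2. Stille coupling of 11 with Bu3SnCH=CH2 (Pd(PPh3)4) would give (2Z)-2-{2-[(4-methoxybenzyl)oxy]ethyl}penta-2,4-dien-1-ol F3. Carbodiimide esterification of F2 with F3 would give the allylic ester (2Z)-2-{2-[(4-methoxybenzyl)oxy]ethyl}penta-2,4-dien-1-yl (3R)-3-methyl-3-[(triethylsilyl)oxy]pent-4-enoate F4. Its Ireland–Claisen rearrangement (LiN(i-Pr)2, Me3SiCl, THF/DMPU, −78 → 23 °C; Z(O)-enolate, chair transition state with the Z allyl terminus) would form C8a–C3a and the C4 methylene in (2S,3S)-3-ethenyl-6-[(4-methoxybenzyl)oxy]-4-methylidene-2-{(2S)-2-[(triethylsilyl)oxy]but-3-en-2-yl}hexanoic acid F5. Ring-closing metathesis of the two vinyl groups with the second-generation Grubbs catalyst would close the cyclopentene and come back to the route at acid 19. In this variant no ring enforces the facial selectivity relative to C1, so a diastereomer separation at F5 or 19 must be expected.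

2. Step 13 (nine-membered lactonisation). Oligomerisation to diolides may outrun the medium-ring closure, and the activated acyl group may lose the β-silyloxy group by elimination. The fallback sets out from aldehyde 5 and iodide 11, makes the ester bond intermolecularly and closes the ring at C3–C3a by an intramolecular Stille coupling. Z-selective Wittig iodo-olefination of 5 (Ph3PCH2I iodide, NaN(SiMe3)2, THF/DMPU, −78 °C) would give methyl (3R,4Z)-5-iodo-3-methyl-3-[(triethylsilyl)oxy]pent-4-enoate F6, and Me3SnOH hydrolysis the acid (3R,4Z)-5-iodo-3-methyl-3-[(triethylsilyl)oxy]pent-4-enoic acid F7. Stannylation of 11 (Me3SnSnMe3, Pd(PPh3)4, toluene, 80 °C) would give (2Z)-2-{2-[(4-methoxybenzyl)oxy]ethyl}-3-(trimethylstannyl)prop-2-en-1-ol F8. Carbodiimide esterification of F7 with F8 would give the iodo stannane ester (2Z)-2-{2-[(4-methoxybenzyl)oxy]ethyl}-3-(trimethylstannyl)prop-2-en-1-yl (3R,4Z)-5-iodo-3-methyl-3-[(triethylsilyl)oxy]pent-4-enoate F9. Stereoretentive ring closure (Pd2(dba)3, AsPh3, N-methylpyrrolidinone, high dilution) would come back to the route at lactone 16.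

3. Step 26 (sulfonyl-carbanion acylation). The base may deprotonate C8a instead of C7 and the C8a enolate would eliminate the C1 silyloxy group, the hindered tertiary carbanion may attack the hindered ester too slowly, or the non-enolisable β-keto sulfone may reopen by retro-Claisen cleavage. The fallback sets out from ester 20 and sulfone 32 and reverses the order of the two bond formations, so that the ring is closed by alkylation of a soft, stabilised anion.
   - Reduction of 20 with i-Bu2AlH (CH2Cl2, −78 °C) would give (1S,2S,5S)-5-{4-[(4-methoxybenzyl)oxy]but-1-en-2-yl}-2-methyl-2-[(triethylsilyl)oxy]cyclopent-3-ene-1-carbaldehyde F10.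
   - Addition of lithiated sulfone 33 would form C7–C8 in the β-hydroxy sulfone F11, obtained as a mixture at C7 and C8.
   - Dess–Martin oxidation would give the β-keto sulfone 4-methoxybenzyl ether F12.
   - DDQ would free the C6 alcohol in the β-keto sulfone alcohol F13.
   - I2/PPh3/imidazole would give the β-keto sulfone iodide F14.
   - Intramolecular C-alkylation of the β-keto sulfone anion (Cs2CO3, DMF, 7-exo-tet) would form C6–C7 and come back to the route at β-keto sulfone 36.

Further compounds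
F1 | step 14 | methyl (3R)-3-methyl-3-[(triethylsilyl)oxy]pent-4-enoate | COC(=O)C[C@@](C)(O[Si](CC)(CC)CC)C=C
F2 | step 14 | (3R)-3-methyl-3-[(triethylsilyl)oxy]pent-4-enoic acid | OC(=O)C[C@@](C)(O[Si](CC)(CC)CC)C=C
F3 | step 14 | (2Z)-2-{2-[(4-methoxybenzyl)oxy]ethyl}penta-2,4-dien-1-ol | OC/C(CCOCc1ccc(OC)cc1)=C\C=C
F4 | step 14 | (2Z)-2-{2-[(4-methoxybenzyl)oxy]ethyl}penta-2,4-dien-1-yl (3R)-3-methyl-3-[(triethylsilyl)oxy]pent-4-enoate | C=C/C=C(\COC(=O)C[C@@](C)(O[Si](CC)(CC)CC)C=C)CCOCc1ccc(OC)cc1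
F5 | step 14 | (2S,3S)-3-ethenyl-6-[(4-methoxybenzyl)oxy]-4-methylidene-2-{(2S)-2-[(triethylsilyl)oxy]but-3-en-2-yl}hexanoic acid | OC(=O)[C@H]([C@@](C)(O[Si](CC)(CC)CC)C=C)[C@H](C=C)C(=C)CCOCc1ccc(OC)cc1
F6 | step 13 | methyl (3R,4Z)-5-iodo-3-methyl-3-[(triethylsilyl)oxy]pent-4-enoate | COC(=O)C[C@@](C)(O[Si](CC)(CC)CC)/C=C\I
F7 | step 13 | (3R,4Z)-5-iodo-3-methyl-3-[(triethylsilyl)oxy]pent-4-enoic acid | OC(=O)C[C@@](C)(O[Si](CC)(CC)CC)/C=C\I
F8 | step 13 | (2Z)-2-{2-[(4-methoxybenzyl)oxy]ethyl}-3-(trimethylstannyl)prop-2-en-1-ol | OC/C(CCOCc1ccc(OC)cc1)=C\[Sn](C)(C)C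
F9 | step 13 | (2Z)-2-{2-[(4-methoxybenzyl)oxy]ethyl}-3-(trimethylstannyl)prop-2-en-1-yl (3R,4Z)-5-iodo-3-methyl-3-[(triethylsilyl)oxy]pent-4-enoate | C[Sn](C)(C)/C=C(\COC(=O)C[C@@](C)(O[Si](CC)(CC)CC)/C=C\I)CCOCc1ccc(OC)cc1
F10 | step 26 | (1S,2S,5S)-5-{4-[(4-methoxybenzyl)oxy]but-1-en-2-yl}-2-methyl-2-[(triethylsilyl)oxy]cyclopent-3-ene-1-carbaldehyde | O=C[C@H]1[C@@H](C(=C)CCOCc2ccc(OC)cc2)C=C[C@]1(C)O[Si](CC)(CC)CC
F11 | step 26 | β-hydroxy sulfone from 33 and F10 (C7–C8 bond, mixture at C7 and C8) | OC([C@H]1[C@@H](C(=C)CCOCc2ccc(OC)cc2)C=C[C@]1(C)O[Si](CC)(CC)CC)C([C@H](C)C[C@H](C=C(C)C)O[Si](C)(C)C(C)(C)C)S(=O)(=O)c3ccccc3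
F12 | step 26 | β-keto sulfone 4-methoxybenzyl ether (C8 ketone, open seven-membered ring) | O=C([C@H]1[C@@H](C(=C)CCOCc2ccc(OC)cc2)C=C[C@]1(C)O[Si](CC)(CC)CC)C([C@H](C)C[C@H](C=C(C)C)O[Si](C)(C)C(C)(C)C)S(=O)(=O)c3ccccc3
F13 | step 26 | β-keto sulfone with free C6 alcohol | O=C([C@H]1[C@@H](C(=C)CCO)C=C[C@]1(C)O[Si](CC)(CC)CC)C([C@H](C)C[C@H](C=C(C)C)O[Si](C)(C)C(C)(C)C)S(=O)(=O)c3ccccc3
F14 | step 26 | β-keto sulfone with C6 iodide | O=C([C@H]1[C@@H](C(=C)CCI)C=C[C@]1(C)O[Si](CC)(CC)CC)C([C@H](C)C[C@H](C=C(C)C)O[Si](C)(C)C(C)(C)C)S(=O)(=O)c3ccccc3
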